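The 14-membered carbocycle is cut at C9–C10. The C10 carboxylic acid with its α-stereocentre, the C9 methylene and the C7–C8 bond (an E-alkene one stage earlier) together are the γ,δ-unsaturated acid left by an ester-enolate Claisen shift. The precursor is therefore a 14-membered lactone in which the acetic acid arm (C10) of the 2,2-dimethyltetrahydrofuran ring esterifies a C7 vinyl carbinol; C6 carries a silyloxymethyl group as the masked second acid. A single [3,3] shift of its silyl ketene acetal trades the ring C7–O bond for C9–C10, turns lactone into carbocycle at constant ring size, sets C10 from C7 and releases the C10 acid.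

Key step: step 17

Remark on numbering: all compounds carry the atom labels of the target. C2 is the methyl-bearing alkene carbon, C3–C15 follow round the carbocycle, C16 is the CMe2 carbon of the oxolane (ring oxygen between C16 and C11), and C6′ is the exocyclic carbon on C6. In 6–8 the ring ketone carbon is C11, the quaternary carbon C2 and the carbinol carbon C3.

Assumption: in step 3 the side chain is taken to enter C2 cis to the isopropenyl group. This centre becomes sp2 in step 6, so only its relation to the C3 carbinol matters.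

Step 1
Reactants: 1 pentane-1,5-diol
Product: 2 5-[(tert-butyldiphenylsilyl)oxy]pentan-1-ol
Conditions: TBDPSCl (1 equiv), imidazole, 1 in excess (3 equiv), THF, 0 °C → rt
Reagents that add atoms: tert-butyl(chloro)diphenylsilane, CC(C)(C)[Si](Cl)(c1ccccc1)c1ccccc1
Why: Silyl ether formation on a symmetrical diol used in excess should stop at the mono-ether, and the surplus diol is removed by aqueous extraction.

Step 2
Reactants: 2 5-[(tert-butyldiphenylsilyl)oxy]pentan-1-ol
Product: 3 5-[(tert-butyldiphenylsilyl)oxy]pentanal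
Conditions: TEMPO (cat.), PhI(OAc)2, CH2Cl2, rt
Reagents that add atoms: none
Why: Oxoammonium (TEMPO/PhI(OAc)2) oxidation of a primary alcohol in dry CH2Cl2 should stop at the aldehyde and leaves the silyl ether untouched.

Step 3
Reactants: 4 (R)-carvone; 3 5-[(tert-butyldiphenylsilyl)oxy]pentanal
Product: 6 (2R,5R)-2-[(1R)-5-(TBDPS-oxy)-1-hydroxypentyl]-2-methyl-5-(prop-1-en-2-yl)cyclohexan-1-one, via lithium enolate 5 (not isolated)
Conditions: L-Selectride (1.05 equiv), THF, −78 °C; then 3, −78 °C; AcOH quench at −78 °C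
Reagents that add atoms: lithium tri-sec-butylborohydride, [Li+].CCC(C)[BH-](C(C)CC)C(C)CC (lithium retained only in intermediate 5; the product gains hydrogen only)
Why: Conjugate hydride reduction of the enone gives the regiodefined tetrasubstituted enolate 5, and its aldol addition to 3 (reductive aldol) should pass through a closed Zimmerman–Traxler chair with the aldehyde chain equatorial and the electrophile entering axially cis to the isopropenyl group, which puts the C2 methyl and the new C3 hydroxyl syn along the C11–C2–C3–C4 zigzag, the relationship that step 6 turns into the Z-alkene.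

Step 4
Reactants: 6 aldol adduct
Product: 7 (2R,5R)-2-[(1R)-5-(TBDPS-oxy)-1-(methanesulfonyloxy)pentyl]-2-methyl-5-(prop-1-en-2-yl)cyclohexan-1-one
Conditions: MsCl, Et3N, DMAP (cat.), CH2Cl2, 0 °C
Reagents that add atoms: methanesulfonyl chloride, CS(Cl)(=O)=O
Why: Sulfonylation of the only hydroxyl group (mesylation via sulfene, which tolerates the neopentyl-type hindrance) should be clean because the quaternary α-carbon rules out elimination to an enone.

Step 5
Reactants: 7 keto mesylate
Product: 8 (2R,5R)-5-(2-hydroxypropan-2-yl)-2-[(1R)-5-(TBDPS-oxy)-1-(methanesulfonyloxy)pentyl]-2-methylcyclohexan-1-one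
Conditions: Mn(dpm)3 (cat.), PhSiH3, O2 (1 atm), i-PrOH/CH2Cl2, 0 °C → rt
Reagents that add atoms: dioxygen, O=O
Why: Mukaiyama hydration (metal hydride hydrogen-atom transfer, then trapping by O2) adds water in the Markovnikov sense to the only alkene present, giving the tertiary C16 alcohol under neutral conditions that should spare ketone, mesylate and silyl ether.

Step 6
Reactants: 8 hydroxy keto mesylate
Product: 10 (4R)-4-[(3Z)-8-(TBDPS-oxy)-3-methyloct-3-en-1-yl]-5,5-dimethyloxolan-2-one, via hydroxy acid 9 (not isolated)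
Conditions: LiOH, THF/H2O, 0 °C → rt; then 1 M HCl (pH 2), rt
Reagents that add atoms: lithium hydroxide, [Li+].[OH-] (supplies the second carboxyl oxygen of 9; one carboxyl oxygen leaves again as water on ring closure)
Why: Grob-type fragmentation of a β-mesyloxy ketone, in which hydroxide (or the neighbouring tertiary alkoxide) adds to the C11 carbonyl and the tetrahedral alkoxide breaks the C11–C2 bond anti-periplanar to the C3–OMs bond, should translate the C2/C3 relative configuration stereospecifically into the Z C2=C3 alkene (C15 cis to C4), and acidification closes the γ-lactone of the tertiary γ-hydroxy acid 9.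

Step 7
Reactants: 10 γ-lactone
Product: 12 (4R)-4-[(3Z)-8-(TBDPS-oxy)-3-methyloct-3-en-1-yl]-5,5-dimethyloxolan-2-yl acetate (both C11 epimers), via aluminium hemiacetal 11 (not isolated)
Conditions: DIBAL-H, CH2Cl2, −78 °C; then pyridine, DMAP, Ac2O, −78 → 0 °C
Reagents that add atoms: diisobutylaluminium hydride, CC(C)C[AlH]CC(C)C (aluminium retained only in intermediate 11); acetic anhydride, CC(=O)OC(C)=O
Why: Reductive acetylation of a lactone (Rychnovsky protocol) should stop at the tetrahedral aluminium hemiacetal at −78 °C and acetylate it in the flask, and the mixed configuration at C11 is erased in step 8.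

Step 8
Reactants: 12 lactol acetate; 13 tert-butyl[(1-methoxyethenyl)oxy]dimethylsilane
Product: 14 methyl 2-[(2S,4R)-4-[(3Z)-8-(TBDPS-oxy)-3-methyloct-3-en-1-yl]-5,5-dimethyloxolan-2-yl]acetate
Conditions: 13 (2 equiv), TMSOTf (0.2 equiv), CH2Cl2, −78 °C
Reagents that add atoms: none
Why: Lewis-acid-mediated C-glycosylation (Mukaiyama-type addition of a silyl ketene acetal to a five-membered oxocarbenium ion) should set C11 as S, with C10 trans to C14 on the ring, because the nucleophile attacks the inside face of the envelope that holds the C13 chain pseudo-equatorial (Woerpel model).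

Step 9
Reactants: 14 silyl ether ester
Product: 15 methyl 2-[(2S,4R)-4-[(3Z)-8-hydroxy-3-methyloct-3-en-1-yl]-5,5-dimethyloxolan-2-yl]acetate
Conditions: TBAF, AcOH, THF, rt
Reagents that add atoms: none
Why: Fluoride-mediated desilylation removes the primary TBDPS group, and the acetic acid buffer keeps the medium from attacking the methyl ester.

Step 10
Reactants: 15 primary alcohol
Product: 16 (5Z)-8-[(3R,5S)-5-(2-methoxy-2-oxoethyl)-2,2-dimethyloxolan-3-yl]-6-methyloct-5-enoic acid
Conditions: TEMPO (cat.), PhI(OAc)2, MeCN/H2O, rt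
Reagents that add atoms: water, O
Why: TEMPO/PhI(OAc)2 oxidation in aqueous acetonitrile takes the primary alcohol through the aldehyde hydrate to the acid and should not touch the trisubstituted alkene or the ester.

Step 11
Reactants: 16 carboxylic acid; 17 (4S)-4-benzyl-1,3-oxazolidin-2-one
Product: 19 N-acyl oxazolidinone of 16, via mixed pivalic anhydride 18 (not isolated)
Conditions: PivCl, Et3N, THF, −20 °C; then LiCl, 17, rt
Reagents that add atoms: pivaloyl chloride, CC(C)(C)C(Cl)=O (retained only in intermediate 18)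
Why: N-Acylation of the Evans auxiliary through a mixed anhydride under LiCl/Et3N conditions avoids strong base, so the methyl ester at C10 is not at risk.

Step 12
Reactants: 19 N-acyl oxazolidinone; 20 acrolein
Product: 22 Evans syn-aldol adduct (C6 S and C7 R as the imide), via dibutylboron enolate 21 (not isolated)
Conditions: Bu2BOTf, i-Pr2NEt, CH2Cl2, −78 → 0 °C; then 20, −78 → 0 °C; pH 7 buffer, MeOH, H2O2, 0 °C
Reagents that add atoms: dibutylboron triflate, CCCCB(CCCC)OS(=O)(=O)C(F)(F)F (boron retained only in intermediate 21)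
Why: In the Evans syn-aldol reaction the Z(O)-boron enolate 21 adds to acrolein through a Zimmerman–Traxler chair on the face away from the benzyl group, so the auxiliary sets C6 and C7 together, and the boron triflate/amine pair enolises the imide but not the methyl ester.

Step 13
Reactants: 22 aldol adduct
Product: 23 methyl 2-[(2S,4R)-4-[(3Z,7R,8R)-8-hydroxy-7-(hydroxymethyl)-3-methyldeca-3,9-dien-1-yl]-5,5-dimethyloxolan-2-yl]acetate
Conditions: NaBH4, THF/H2O, 0 °C → rt
Reagents that add atoms: none
Why: Reductive cleavage of the N-acyl oxazolidinone by borohydride in aqueous THF gives the C6′ primary alcohol without epimerising C6 and returns the auxiliary, while the unactivated methyl ester should react far more slowly.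

Step 14
Reactants: 23 diol
Product: 24 methyl 2-[(2S,4R)-4-[(3Z,7R,8R)-7-(TBS-oxymethyl)-8-hydroxy-3-methyldeca-3,9-dien-1-yl]-5,5-dimethyloxolan-2-yl]acetate
Conditions: TBSCl (1.05 equiv), imidazole, CH2Cl2, 0 °C
Reagents that add atoms: tert-butyl(chloro)dimethylsilane, CC(C)(C)[Si](C)(C)Cl
Why: Silyl ether formation should select the primary C6′ hydroxyl over the hindered secondary allylic C7 hydroxyl on steric grounds.

Step 15
Reactants: 24 hydroxy ester
Product: 25 seco acid 2-[(2S,4R)-4-[(3Z,7R,8R)-7-(TBS-oxymethyl)-8-hydroxy-3-methyldeca-3,9-dien-1-yl]-5,5-dimethyloxolan-2-yl]acetic acid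
Conditions: LiOH, THF/MeOH/H2O, rt; then 1 M HCl to pH 4, 0 °C
Reagents that add atoms: lithium hydroxide, [Li+].[OH-]
Why: Saponification of the methyl ester should leave the TBS ether and the allylic alcohol intact, and hydroxide does not enolise the β-alkoxy ester, so the oxolane ring stays closed.

Step 16
Reactants: 25 seco acid
Product: 27 (2Z,6R,7R,11S,13R)-14-membered macrolactone, via mixed trichlorobenzoic anhydride 26 (not isolated)
Conditions: 2,4,6-Cl3C6H2COCl, Et3N, THF, rt; then slow addition to DMAP, toluene, 80 °C (high dilution)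
Reagents that add atoms: 2,4,6-trichlorobenzoyl chloride, O=C(Cl)c1c(Cl)cc(Cl)cc1Cl (retained only in intermediate 26)
Why: In the Yamaguchi macrolactonisation the mixed anhydride acylates DMAP and the acylpyridinium ion is captured by the C7 hydroxyl under high dilution, which should close the 14-membered lactone with retention at C7.

Step 17
Reactants: 27 macrolactone
Product: 30 (2Z,7E,6S,10S,11S,13R)-carbocyclic C10 acid, via silyl ketene acetal 28 (not isolated), via trimethylsilyl ester 29 (not isolated)
Conditions: TMSCl/Et3N, THF, −100 °C; LDA, −100 → −78 °C; then rt → 65 °C; mild aqueous work-up (aq. NH4Cl)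
Reagents that add atoms: chlorotrimethylsilane, C[Si](C)(C)Cl (retained only in intermediates 28 and 29)
Why: LDA removes a C10 proton through the cyclic Ireland transition state to give the kinetic E(O)-enolate (C11 trans to O–Li and cis to the ring oxygen), which TMSCl already present in the flask traps as ketene acetal 28 before the enolate can expel the β C11–O bond. On warming, 28 undergoes the concerted suprafacial [3,3]-sigmatropic shift of an Ireland–Claisen rearrangement, the closest known type being the rearrangement of macrolactone silyl ketene acetals to carbocycles. The 14-membered carbocycle is closed by bond transposition inside the existing 14-membered lactone and not by an end-to-end cyclisation: in a six-membered chair transition state spanned by the ten-atom C6–C11 tether, C9–C10 forms as C7–O breaks and the O–C(=O) unit leaves the ring as the carboxyl group. C10 is set by chirality transfer from C7 (R), since the C6 arm sits equatorial at C7 and C11 axial at C10, which leads to 10S and to an E C7=C8 alkene. The step needs one ketene acetal geometry, a chair and not a boat, and silylation that outruns β-elimination; kinetic enolisation without a polar additive, the equatorial preference of the branched C6 arm, the long tether and the internal quench at −100 °C are meant to secure these. Mild aqueous work-up cleaves silyl ester 29 to acid 30.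

Step 18
Reactants: 30 unsaturated carbocyclic acid
Product: 31 (2Z,6R,10S,11S,13R)-7,8-dihydro acid
Conditions: 2-nitrobenzenesulfonylhydrazide (NBSH, limited excess), Et3N, CH2Cl2, rt
Reagents that add atoms: none
Why: Diimide reduction (concerted syn delivery of two hydrogens) is markedly faster for the E-disubstituted C7=C8 alkene than for the trisubstituted C2=C3 alkene, so a limited charge of the diimide source should saturate C7=C8 only and no stereocentre is touched.

Step 19
Reactants: 31 silyl ether acid
Product: 32 (2Z,6R,10S,11S,13R)-C6-hydroxymethyl acid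
Conditions: HF·pyridine, THF/pyridine, 0 °C → rt
Reagents that add atoms: none
Why: Fluoride cleavage of the primary TBS ether under buffered conditions should not affect the carboxylic acid, the oxolane or the alkene.

Step 20
Reactants: 32 hydroxy acid
Product: 33 target diacid CNP0115244.1
Conditions: TEMPO (cat.), PhI(OAc)2, MeCN/H2O, rt
Reagents that add atoms: water, O
Why: TEMPO/PhI(OAc)2 oxidation in aqueous acetonitrile converts the primary alcohol to the acid under near-neutral conditions, which should avoid epimerisation of C6 at the aldehyde stage and leave the alkene alone.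

Compound list

1 | pentane-1,5-diol | OCCCCCO | starting material
2 | 5-[(tert-butyldiphenylsilyl)oxy]pentan-1-ol | OCCCCCO[Si](c1ccccc1)(c1ccccc1)C(C)(C)C | intermediate
3 | 5-[(tert-butyldiphenylsilyl)oxy]pentanal | O=CCCCCO[Si](c1ccccc1)(c1ccccc1)C(C)(C)C | intermediate
4 | (R)-(−)-carvone | CC1=CC[C@H](CC1=O)C(C)=C | starting material
5 | lithium (5R)-2-methyl-5-(prop-1-en-2-yl)cyclohex-1-en-1-olate (not isolated) | CC1=C(O[Li])C[C@@H](CC1)C(C)=C | intermediate
6 | (2R,5R)-2-[(1R)-5-[(tert-butyldiphenylsilyl)oxy]-1-hydroxypentyl]-2-methyl-5-(prop-1-en-2-yl)cyclohexan-1-one (side chain cis to isopropenyl) | O=C1C[C@H](C(C)=C)CC[C@]1(C)[C@H](O)CCCCO[Si](c2ccccc2)(c2ccccc2)C(C)(C)C | intermediate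
7 | (2R,5R)-2-[(1R)-5-[(tert-butyldiphenylsilyl)oxy]-1-(methanesulfonyloxy)pentyl]-2-methyl-5-(prop-1-en-2-yl)cyclohexan-1-one | O=C1C[C@H](C(C)=C)CC[C@]1(C)[C@H](OS(C)(=O)=O)CCCCO[Si](c2ccccc2)(c2ccccc2)C(C)(C)C | intermediate
8 | (2R,5R)-5-(2-hydroxypropan-2-yl)-2-[(1R)-5-[(tert-butyldiphenylsilyl)oxy]-1-(methanesulfonyloxy)pentyl]-2-methylcyclohexan-1-one | O=C1C[C@H](C(C)(C)O)CC[C@]1(C)[C@H](OS(C)(=O)=O)CCCCO[Si](c2ccccc2)(c2ccccc2)C(C)(C)C | intermediate
9 | (3R,6Z)-11-[(tert-butyldiphenylsilyl)oxy]-3-(2-hydroxypropan-2-yl)-6-methylundec-6-enoic acid (not isolated) | OC(=O)C[C@H](C(C)(C)O)CC/C(C)=C\CCCCO[Si](c1ccccc1)(c1ccccc1)C(C)(C)C | intermediate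
10 | (4R)-4-[(3Z)-8-[(tert-butyldiphenylsilyl)oxy]-3-methyloct-3-en-1-yl]-5,5-dimethyloxolan-2-one | O=C1C[C@@H](CC/C(C)=C\CCCCO[Si](c2ccccc2)(c2ccccc2)C(C)(C)C)C(C)(C)O1 | intermediate
11 | O-diisobutylaluminium hemiacetal of 10 (not isolated; C11 unassigned) | CC(C)C[Al](CC(C)C)OC1C[C@@H](CC/C(C)=C\CCCCO[Si](c2ccccc2)(c2ccccc2)C(C)(C)C)C(C)(C)O1 | intermediate
12 | (4R)-4-[(3Z)-8-[(tert-butyldiphenylsilyl)oxy]-3-methyloct-3-en-1-yl]-5,5-dimethyloxolan-2-yl acetate (both C11 epimers) | CC(=O)OC1C[C@@H](CC/C(C)=C\CCCCO[Si](c2ccccc2)(c2ccccc2)C(C)(C)C)C(C)(C)O1 | intermediate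
13 | tert-butyl[(1-methoxyethenyl)oxy]dimethylsilane | C=C(OC)O[Si](C)(C)C(C)(C)C | starting material
14 | methyl 2-[(2S,4R)-4-[(3Z)-8-[(tert-butyldiphenylsilyl)oxy]-3-methyloct-3-en-1-yl]-5,5-dimethyloxolan-2-yl]acetate (2,4-trans) | COC(=O)C[C@@H]1C[C@@H](CC/C(C)=C\CCCCO[Si](c2ccccc2)(c2ccccc2)C(C)(C)C)C(C)(C)O1 | intermediate
15 | methyl 2-[(2S,4R)-4-[(3Z)-8-hydroxy-3-methyloct-3-en-1-yl]-5,5-dimethyloxolan-2-yl]acetate | COC(=O)C[C@@H]1C[C@@H](CC/C(C)=C\CCCCO)C(C)(C)O1 | intermediate
16 | (5Z)-8-[(3R,5S)-5-(2-methoxy-2-oxoethyl)-2,2-dimethyloxolan-3-yl]-6-methyloct-5-enoic acid | COC(=O)C[C@@H]1C[C@@H](CC/C(C)=C\CCCC(O)=O)C(C)(C)O1 | intermediate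
17 | (4S)-4-benzyl-1,3-oxazolidin-2-one | O=C1N[C@@H](Cc2ccccc2)CO1 | starting material
18 | mixed anhydride of 16 and pivalic acid (not isolated) | COC(=O)C[C@@H]1C[C@@H](CC/C(C)=C\CCCC(=O)OC(=O)C(C)(C)C)C(C)(C)O1 | intermediate
19 | methyl 2-[(2S,4R)-4-[(3Z)-8-[(4S)-4-benzyl-2-oxo-1,3-oxazolidin-3-yl]-3-methyl-8-oxooct-3-en-1-yl]-5,5-dimethyloxolan-2-yl]acetate | COC(=O)C[C@@H]1C[C@@H](CC/C(C)=C\CCCC(=O)N2[C@@H](Cc3ccccc3)COC2=O)C(C)(C)O1 | intermediate
20 | acrolein (prop-2-enal) | C=CC=O | starting material
21 | Z(O)-dibutylboron enolate of 19 (C5 cis to O–B; not isolated) | COC(=O)C[C@@H]1C[C@@H](CC/C(C)=C\CC/C=C(\OB(CCCC)CCCC)N2[C@@H](Cc3ccccc3)COC2=O)C(C)(C)O1 | intermediate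
22 | methyl 2-[(2S,4R)-4-[(3Z,7S,8R)-7-{[(4S)-4-benzyl-2-oxo-1,3-oxazolidin-3-yl]carbonyl}-8-hydroxy-3-methyldeca-3,9-dien-1-yl]-5,5-dimethyloxolan-2-yl]acetate (syn-aldol) | COC(=O)C[C@@H]1C[C@@H](CC/C(C)=C\CC[C@H](C(=O)N2[C@@H](Cc3ccccc3)COC2=O)[C@@H](C=C)O)C(C)(C)O1 | intermediate
23 | methyl 2-[(2S,4R)-4-[(3Z,7R,8R)-8-hydroxy-7-(hydroxymethyl)-3-methyldeca-3,9-dien-1-yl]-5,5-dimethyloxolan-2-yl]acetate | COC(=O)C[C@@H]1C[C@@H](CC/C(C)=C\CC[C@H](CO)[C@@H](C=C)O)C(C)(C)O1 | intermediate
24 | methyl 2-[(2S,4R)-4-[(3Z,7R,8R)-7-{[(tert-butyldimethylsilyl)oxy]methyl}-8-hydroxy-3-methyldeca-3,9-dien-1-yl]-5,5-dimethyloxolan-2-yl]acetate | COC(=O)C[C@@H]1C[C@@H](CC/C(C)=C\CC[C@H](CO[Si](C)(C)C(C)(C)C)[C@@H](C=C)O)C(C)(C)O1 | intermediate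
25 | 2-[(2S,4R)-4-[(3Z,7R,8R)-7-{[(tert-butyldimethylsilyl)oxy]methyl}-8-hydroxy-3-methyldeca-3,9-dien-1-yl]-5,5-dimethyloxolan-2-yl]acetic acid (seco acid) | OC(=O)C[C@@H]1C[C@@H](CC/C(C)=C\CC[C@H](CO[Si](C)(C)C(C)(C)C)[C@@H](C=C)O)C(C)(C)O1 | intermediate
26 | mixed anhydride of 25 and 2,4,6-trichlorobenzoic acid (not isolated) | O=C(C[C@@H]1C[C@@H](CC/C(C)=C\CC[C@H](CO[Si](C)(C)C(C)(C)C)[C@@H](C=C)O)C(C)(C)O1)OC(=O)c1c(Cl)cc(Cl)cc1Cl | intermediate
27 | (2Z,6R,7R,11S,13R)-14-membered macrolactone: ring C2–C7, O, C(=O), C10–C15; lactone oxygen on C7, which also carries the vinyl group C8=C9; C6 bears CH2OTBS; C11 and C13 are bridged by O–C16Me2 (2,2-dimethyloxolane, C10 and C14 trans); C2 bears methyl | C/C1=C/CC[C@H](CO[Si](C)(C)C(C)(C)C)[C@@H](C=C)OC(=O)C[C@@H]2C[C@@H](CC1)C(C)(C)O2 | intermediate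
28 | trimethylsilyl ketene acetal of 27 with C11 cis to the ring oxygen and trans to OSiMe3 (not isolated) | C/C1=C/CC[C@H](CO[Si](C)(C)C(C)(C)C)[C@@H](C=C)O/C(O[Si](C)(C)C)=C\[C@@H]2C[C@@H](CC1)C(C)(C)O2 | intermediate
29 | trimethylsilyl ester of 30 (not isolated) | C/C1=C/CC[C@H](CO[Si](C)(C)C(C)(C)C)/C=C/C[C@H](C(=O)O[Si](C)(C)C)[C@@H]2C[C@@H](CC1)C(C)(C)O2 | intermediate
30 | (2Z,7E,6S,10S,11S,13R)-carbocyclic acid: 14-membered ring C2–C15 with Z C2=C3 and E C7=C8; C10 bears CO2H, C6 bears CH2OTBS; oxolane bridge C11–O–C16Me2–C13 | C/C1=C/CC[C@H](CO[Si](C)(C)C(C)(C)C)/C=C/C[C@H](C(=O)O)[C@@H]2C[C@@H](CC1)C(C)(C)O2 | intermediate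
31 | (2Z,6R,10S,11S,13R)-7,8-dihydro derivative of 30 | C/C1=C/CC[C@H](CO[Si](C)(C)C(C)(C)C)CCC[C@H](C(=O)O)[C@@H]2C[C@@H](CC1)C(C)(C)O2 | intermediate
32 | (2Z,6R,10S,11S,13R)-C6-hydroxymethyl C10-acid | C/C1=C/CC[C@H](CO)CCC[C@H](C(=O)O)[C@@H]2C[C@@H](CC1)C(C)(C)O2 | intermediate
33 | CNP0115244.1, (2Z,6R,10S,11S,13R)-diacid | C/C1=C/CC[C@H](C(=O)O)CCC[C@H](C(=O)O)[C@@H]2C[C@@H](CC1)C(C)(C)O2 | target

Total step count: 20.
Longest linear sequence: 20 steps (pentane-1,5-diol to 33; 18 steps from (R)-carvone).

Steps most likely to fail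

1. Step 17. Chirality transfer may run through the other ketene acetal geometry or through a boat, because the macrocycle and not the base may decide the shape of the enolate; the C10 epimer would then form. Fallback: the route leaves at seco acid 25. Mitsunobu macrolactonisation (PPh3, DIAD, toluene, high dilution) closes the ring by activating the C7 hydroxyl, so the carboxylate enters with inversion and gives the C7-epimeric lactone F1. Enolisation of F1 under conditions that favour the opposite enolate geometry (LDA, THF/DMPU, TMSCl, −78 °C) gives the ketene acetal F2, with C11 trans to the ring oxygen. In the chair with the C6 arm equatorial, the inverted C7 and the inverted ketene acetal geometry compensate, so F2 should rearrange to the same silyl ester 29. The route is rejoined at acid 30.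

2. Step 3. Simple diastereoselection in the aldol may be poor or reversed (aldehyde chain axial, or a boat), and the wrong C3 carbinol epimer would be carried into the E-alkene by the anti fragmentation. Fallback: the route leaves at 3 and 4. The other carbinol epimer F3 is collected by chromatography, or made the major product by transmetalating enolate 5 to titanium with ClTi(Oi-Pr)3 before 3 is added. It is sent through a syn-elimination sequence that is stereocomplementary to the Grob fragmentation. Mukaiyama hydration as in step 5 gives keto diol F4. Baeyer–Villiger oxidation (m-CPBA, NaHCO3, CH2Cl2), with migration of the quaternary C2 and retention, gives the seven-membered lactone F5. The tertiary C16 hydroxyl translactonises F5 (cat. CSA, CH2Cl2) to the γ-lactone diol F6. Thiocarbonyldiimidazole (DMAP, toluene, 80 °C) gives the cyclic thionocarbonate F7. Corey–Winter elimination (1,3-dimethyl-2-phenyl-1,3,2-diazaphospholidine, 40 °C) removes both oxygens from the same side and should give the Z-alkene. The route is rejoined at lactone 10.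

3. Step 8. The gem-dimethyl group next to C13 may change the preferred envelope of the oxocarbenium ion, so that the ketene acetal attacks the other face of C11 and the cis-2,4 isomer forms. Fallback: the route leaves at lactone 10. Claisen-type addition of the lithium enolate of methyl acetate (LDA, MeOAc, THF, −78 °C) gives the hemiketal F8. Reduction of F8 with Et3SiH and BF3·OEt2 (CH2Cl2, −78 → −40 °C) generates the C11 oxocarbenium ion that already carries the acetate arm and delivers hydride to it. The same facial bias then places hydrogen where the carbon nucleophile would have gone and the acetate arm trans to C14. The route is rejoined at ester 14.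

Further compounds

F1 | step 17 | (2Z,6R,7S,11S,13R)-macrolactone, the C7 epimer of 27 | C/C1=C/CC[C@H](CO[Si](C)(C)C(C)(C)C)[C@H](C=C)OC(=O)C[C@@H]2C[C@@H](CC1)C(C)(C)O2
F2 | step 17 | trimethylsilyl ketene acetal of F1 with C11 trans to the ring oxygen | C/C1=C/CC[C@H](CO[Si](C)(C)C(C)(C)C)[C@H](C=C)O/C(O[Si](C)(C)C)=C/[C@@H]2C[C@@H](CC1)C(C)(C)O2
F3 | step 3 | (2R,5R)-2-[(1S)-5-[(tert-butyldiphenylsilyl)oxy]-1-hydroxypentyl]-2-methyl-5-(prop-1-en-2-yl)cyclohexan-1-one, the carbinol epimer of 6 | O=C1C[C@H](C(C)=C)CC[C@]1(C)[C@@H](O)CCCCO[Si](c2ccccc2)(c2ccccc2)C(C)(C)C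
F4 | step 3 | keto diol from hydration of F3 (tertiary C16 alcohol) | O=C1C[C@H](C(C)(C)O)CC[C@]1(C)[C@@H](O)CCCCO[Si](c2ccccc2)(c2ccccc2)C(C)(C)C
F5 | step 3 | seven-membered lactone (oxepan-2-one) from Baeyer–Villiger oxidation of F4, oxygen inserted between C11 and C2 | O=C1C[C@H](C(C)(C)O)CC[C@@](C)(O1)[C@@H](O)CCCCO[Si](c2ccccc2)(c2ccccc2)C(C)(C)C
F6 | step 3 | γ-lactone with the vicinal C2 (tertiary) and C3 (secondary) diol in the side chain | O=C1C[C@@H](CC[C@@](C)(O)[C@@H](O)CCCCO[Si](c2ccccc2)(c2ccccc2)C(C)(C)C)C(C)(C)O1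
F7 | step 3 | cyclic thionocarbonate of F6 | O=C1C[C@@H](CC[C@@]2(C)OC(=S)O[C@H]2CCCCO[Si](c3ccccc3)(c3ccccc3)C(C)(C)C)C(C)(C)O1
F8 | step 8 | methyl 2-[(4R)-2-hydroxy-4-[(3Z)-8-[(tert-butyldiphenylsilyl)oxy]-3-methyloct-3-en-1-yl]-5,5-dimethyloxolan-2-yl]acetate (hemiketal) | COC(=O)CC1(O)C[C@@H](CC/C(C)=C\CCCCO[Si](c2ccccc2)(c2ccccc2)C(C)(C)C)C(C)(C)O1
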